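**Frozen clock.** The decision is to carry one hand-reckoned quantity from run to run.

| flask | starting material | partner | time |
|---|---|---|---|
| beta | 0.0800 M | 0.0800 M |  |
| eta | 0.0400 M | 0.0400 M |  |
| alpha | 0.0800 M | 0.0400 M |  |
| theta | 0.0800 M | 0.0230 M | 27 min |

| run | time / min | [target] / M |
|---|---|---|
| beta run | 1.5 | 0.0037 |
| beta run | 4.7 | 0.0109 |
| beta run | 8.9 | 0.0177 |
| beta run | 14 | 0.0234 |
| beta run | 20 | 0.0273 |
| beta run | 27 | 0.0304 |
| eta run | 1.5 | 8 × 10⁻⁴ |
| eta run | 4.7 | 0.0032 |
| eta run | 8.9 | 0.0049 |
| eta run | 14 | 0.0053 |
| eta run | 20 | 0.0088 |
| eta run | 27 | 0.0078 |
| alpha run | 1.5 | 0.0012 |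
| alpha run | 4.7 | 0.0021 |
| alpha run | 8.9 | 0.0051 |
| alpha run | 14 | 0.0074 |
| alpha run | 20 | 0.0086 |
| alpha run | 27 | 0.0102 |

(each reading ± 4 × 10⁻⁴ M)

1. apparent order in [partner] of the starting rate, round the charge of the beta run (the rate where two percent of its starting material have turned into target)
2. apparent order in [starting material] of the starting rate, round the charge of the beta run (the rate where two percent of its starting material have turned into target) (one fixed amount of target, the same in the runs compared)
3. target in the theta run at 27 min, as a share of the starting material charged

- Overall: starting material + partner -> target.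
- Constant volume, constant temperature.
- Bound and free are read together.
- "The second partner" is partner.
- An order is taken over about fifteen percent of the charge, up and down.

**Starting rates.** Over the first 8.9 min, target forms at a mean 0.00199 M min⁻¹ in the beta run, 5.73 × 10⁻⁴ M min⁻¹ in the alpha run and 5.51 × 10⁻⁴ M min⁻¹ in the eta run. Halving the partner from beta to alpha gives my reading of order 1.80 in partner. Halving the starting material from alpha to eta gives 0.0577 in starting material, as a reading: the two target values behind it differ by 2.00 × 10⁻⁴ M, less than the scatter of 4 × 10⁻⁴ M.

**The slowing.** In the beta run, the rate falls from 0.00247 M min⁻¹ in the first interval to 4.43 × 10⁻⁴ M min⁻¹ in the last, a factor of 5.57. The squared loss of partner gives a factor of 2.45, which leaves a further fade of 2.27 as read.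

**Reciprocal clock.** If the rate goes with the square of partner, and partner is its charge less the target made, both factors fold into the reciprocal clock, the gain in reciprocal partner by a given time, which is then the rate constant summed over that time. At 27 min it reads 8.56 L mol⁻¹ in alpha and 7.66 L mol⁻¹ in beta. In eta it reads 6.06 L mol⁻¹, from a last reading lower than the one before it. The theta run shares the starting material of alpha, and its partner charge lies closer to alpha than to beta, so I freeze the alpha clock. Added to the reciprocal of the theta charge, it leaves 0.0192 M of partner, or 4.73% of the starting material as target.

**The forecast.** It gives 2 in partner, 0.1 in starting material and 4.6% for the theta run, and reads the fade as “something dying with time”. My figures above stand apart from these, with 4.73% for the theta run.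

**The result.** The flask gives 2.1 in partner, −0.14 in starting material and 4.67% for the theta run, so the forecast parts from it on the sign of the order in starting material.

    starting material + 2 partner → target + partner (63.60 L² mol⁻² min⁻¹)
    starting material → decomposed substrate (0.1554 min⁻¹)
    starting material + partner ⇌ idle substrate-reagent adduct, settled at all times (37.70 L mol⁻¹)

**What ran.** In the theta run, the target step ran on free starting material and partner while the same free starting material went to decomposed substrate with 0.155 min⁻¹, and the idle substrate-reagent adduct stood in fast equilibrium with both at 37.7 L mol⁻¹. Read back from this result, the theta clock at 27 min stands at 8.44 L mol⁻¹, against the 8.56 L mol⁻¹ carried from the alpha run. In the beta run the same quantity stood at 4.17 L mol⁻¹ at 10.4 min, where target came to a quarter of the starting material charged.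

The data were computed for substances that don't exist; scatter was added.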